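The route rests on cutting ring C of the dihydroflavonol at O1–C8a and then at C3–O and C2–C3, so that the C4 ketone, the C3 carbinol and the benzylic C2–O of ring C are read as an α,β-dioxygenated aryl ketone. One rhodium-carbenoid operation joins an α-diazoketone carrying ring A, 4-methoxybenzyl alcohol and the ring B aldehyde, making both bonds and both stereocentres (anti, 2R,3R) under chiral phosphoric acid control without closing a ring. The precursor is 2-diazo-1-[2-fluoro-4-(geranyloxy)phenyl]ethanone; its ortho fluorine later lets the C2 alkoxide close ring C by SNAr with retention at C2.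

Key step: step 4

Remark: flavanone numbering (O1, C2, C3, C4, C4a, C8a) is used for open-chain intermediates too, geranyl = (2E)-3,7-dimethylocta-2,6-dien-1-yl, TIPS = triisopropylsilyl, PMB = 4-methoxybenzyl; it is assumed that the (2R,3R) descriptors of aldol 10 and of the target denote the same spatial arrangement, which holds because ring closure breaks no bond at C2 or C3 and the CIP ranking at both centres stays the same.

Step 1
Reactants: 1 1-(2-fluoro-4-hydroxyphenyl)ethanone; 2 geranyl bromide
Product: 3 1-[2-fluoro-4-(geranyloxy)phenyl]ethanone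
Conditions: K2CO3 (1.5 equiv), acetone, 50 °C
Reagents that add atoms: none
Why: Williamson O-alkylation (SN2) of the para-acyl phenoxide with the primary allylic bromide, which leaves the E alkene untouched and does not disturb the aryl fluoride at this temperature.

Step 2
Reactants: 3 1-[2-fluoro-4-(geranyloxy)phenyl]ethanone
Product: 5 2-diazo-1-[2-fluoro-4-(geranyloxy)phenyl]ethanone, via trifluoroacetyl ketone 4 (not isolated)
Conditions: LiN(SiMe3)2, THF, −78 °C, then CF3CO2CH2CF3; cold 5% HCl wash; crude 4, p-ABSA, Et3N, H2O (1 equiv), MeCN, rt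
Reagents that add atoms: 4-acetamidobenzenesulfonyl azide (p-ABSA), CC(=O)Nc1ccc(cc1)S(=O)(=O)N=[N+]=[N-]; 2,2,2-trifluoroethyl trifluoroacetate, FC(F)(F)COC(=O)C(F)(F)F (its CF3CO group stays in 4 only)
Why: Danheiser detrifluoroacetylative diazo transfer, in which the lithium enolate is C-trifluoroacetylated to 4 and the enolate of 4 adds to the sulfonyl azide and fragments with loss of the trifluoroacetyl group, so the terminal diazoketone forms without an acid chloride or HCl that would endanger the geranyl ether.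

Step 3
Reactants: 6 3,4-dihydroxybenzaldehyde
Product: 7 3,4-bis(triisopropylsilyloxy)benzaldehyde
Conditions: TIPSCl (2.5 equiv), imidazole (5 equiv), DMF, 40 °C
Reagents that add atoms: chlorotriisopropylsilane (TIPSCl), CC(C)[Si](Cl)(C(C)C)C(C)C
Why: Imidazole-promoted silylation of both phenols, with TIPS chosen over tert-butyldimethylsilyl because aryl TIPS ethers should resist the alkoxide and fluoride ion of step 5 yet still leave with buffered fluoride in step 7.

Step 4
Reactants: 5 2-diazo-1-[2-fluoro-4-(geranyloxy)phenyl]ethanone; 7 3,4-bis(triisopropylsilyloxy)benzaldehyde; 8 4-methoxybenzyl alcohol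
Product: 10 (2R,3R)-3-[3,4-bis(triisopropylsilyloxy)phenyl]-1-[2-fluoro-4-(geranyloxy)phenyl]-3-hydroxy-2-(4-methoxybenzyloxy)propan-1-one, via Z enol 9 (not isolated)
Conditions: Rh2(OAc)4 (2 mol%), TRIP [3,3'-bis(2,4,6-triisopropylphenyl)-BINOL hydrogen phosphate] (10 mol%; the enantiomer that screening shows to deliver (2R,3R)-10), 7 (1.5 equiv), 8 (1.2 equiv), 4 Å MS, CH2Cl2, −20 °C, 5 added over 2 h
Reagents that add atoms: none
Why: Rh2(OAc)4 (divalent rhodium) extrudes N2 from 5 to give a rhodium carbenoid, the O–H of 8 adds to it to form a protic oxonium ylide that relays a proton to give Z enol 9, and 9 adds through carbon to the phosphoric-acid-activated aldehyde 7 before the 1,2-proton shift can deliver the plain O–H insertion product, so that C3–O and C2–C3 are made in one flask. The closest known reaction type is the dirhodium/chiral Brønsted acid three-component aldol- and Mannich-type interception of alcohol-derived oxonium ylides from diazo esters and diazoacetophenones. No ring is closed in this step. C2 (the carbinol carbon, from the formyl group) and C3 (from the diazo carbon) are both set in the C–C bond-forming transition state, where the bifunctional phosphate binds the enol O–H and the formyl oxygen and so dictates the aldehyde face for C2 and the enol face for C3, the catalyst antipode being chosen for the (2R,3R) sense. The step needs trapping to beat the proton shift and needs anti selectivity: the donor-substituted and hence nucleophilic aryl ketone enol, slow addition of 5, excess 7 and acid activation of the electron-rich formyl group serve the first, and the cyclic hydrogen-bonded array with the two aryl-bearing ends held apart serves the second. The C–F bond and the trisubstituted geranyl alkenes are spectators, since ylide formation with the alcohol is faster than cyclopropanation.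

Step 5
Reactants: 10 (2R,3R)-3-[3,4-bis(triisopropylsilyloxy)phenyl]-1-[2-fluoro-4-(geranyloxy)phenyl]-3-hydroxy-2-(4-methoxybenzyloxy)propan-1-one
Product: 11 (2R,3R)-2-[3,4-bis(triisopropylsilyloxy)phenyl]-7-(geranyloxy)-3-(4-methoxybenzyloxy)-2,3-dihydro-4H-chromen-4-one
Conditions: KN(SiMe3)2 (1.05 equiv), THF, −78 to 0 °C; pH 7 buffer
Reagents that add atoms: none
Why: Intramolecular SNAr O-arylation, in which the potassium alkoxide on the C2 oxygen adds to C8a (ortho to, and activated by, the C4 ketone) and fluoride leaves from the Meisenheimer adduct in a six-membered ring closure that breaks no bond at C2 or C3, while the single equivalent of base ends as insoluble KF so that neither the aldolate nor the enolisable product lingers in base.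

Step 6
Reactants: 11 (2R,3R)-2-[3,4-bis(triisopropylsilyloxy)phenyl]-7-(geranyloxy)-3-(4-methoxybenzyloxy)-2,3-dihydro-4H-chromen-4-one
Product: 12 (2R,3R)-2-[3,4-bis(triisopropylsilyloxy)phenyl]-7-(geranyloxy)-3-hydroxy-2,3-dihydro-4H-chromen-4-one
Conditions: DDQ (1.3 equiv), CH2Cl2/pH 7 buffer (10:1), 0 °C
Reagents that add atoms: none
Why: Oxidative PMB ether cleavage by DDQ (benzylic hydride abstraction, then hydrolysis of the oxocarbenium ion), in which the geranyl OCH2 should react more slowly because its aryloxy oxygen is deactivated by the para ketone, and in which silyl ethers and both stereocentres are untouched.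

Step 7
Reactants: 12 (2R,3R)-2-[3,4-bis(triisopropylsilyloxy)phenyl]-7-(geranyloxy)-3-hydroxy-2,3-dihydro-4H-chromen-4-one
Product: 13 (2R,3R)-2-(3,4-dihydroxyphenyl)-7-(geranyloxy)-3-hydroxy-2,3-dihydro-4H-chromen-4-one (target)
Conditions: Bu4NF/AcOH (1:1, 2.5 equiv), THF, 0 °C, argon
Reagents that add atoms: none
Why: Fluoride-mediated cleavage of the two aryl silyl ethers, buffered with acetic acid so that the oxidation-prone catechol and the epimerisable 3-hydroxychromanone do not meet free phenoxide base, with no bond at C2 or C3 affected.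

Compound list
1 | 1-(2-fluoro-4-hydroxyphenyl)ethanone | CC(=O)c1ccc(O)cc1F | starting material
2 | geranyl bromide, (2E)-1-bromo-3,7-dimethylocta-2,6-diene | CC(C)=CCC/C(C)=C/CBr | starting material
3 | 1-[2-fluoro-4-(geranyloxy)phenyl]ethanone | CC(C)=CCC/C(C)=C/COc1ccc(C(C)=O)c(F)c1 | intermediate
4 | 4,4,4-trifluoro-1-[2-fluoro-4-(geranyloxy)phenyl]butane-1,3-dione (not isolated) | CC(C)=CCC/C(C)=C/COc1ccc(C(=O)CC(=O)C(F)(F)F)c(F)c1 | intermediate
5 | 2-diazo-1-[2-fluoro-4-(geranyloxy)phenyl]ethanone | CC(C)=CCC/C(C)=C/COc1ccc(C(=O)C=[N+]=[N-])c(F)c1 | intermediate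
6 | 3,4-dihydroxybenzaldehyde | O=Cc1ccc(O)c(O)c1 | starting material
7 | 3,4-bis(triisopropylsilyloxy)benzaldehyde | O=Cc1ccc(O[Si](C(C)C)(C(C)C)C(C)C)c(O[Si](C(C)C)(C(C)C)C(C)C)c1 | intermediate
8 | 4-methoxybenzyl alcohol | COc1ccc(CO)cc1 | starting material
9 | (Z)-1-[2-fluoro-4-(geranyloxy)phenyl]-2-(4-methoxybenzyloxy)ethen-1-ol (not isolated; tautomer of the oxonium ylide) | CC(C)=CCC/C(C)=C/COc1ccc(c(F)c1)/C(O)=C/OCc1ccc(OC)cc1 | intermediate
10 | (2R,3R)-3-[3,4-bis(triisopropylsilyloxy)phenyl]-1-[2-fluoro-4-(geranyloxy)phenyl]-3-hydroxy-2-(4-methoxybenzyloxy)propan-1-one | CC(C)=CCC/C(C)=C/COc1ccc(c(F)c1)C(=O)[C@H](OCc1ccc(OC)cc1)[C@H](O)c1ccc(O[Si](C(C)C)(C(C)C)C(C)C)c(O[Si](C(C)C)(C(C)C)C(C)C)c1 | intermediate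
11 | (2R,3R)-2-[3,4-bis(triisopropylsilyloxy)phenyl]-7-(geranyloxy)-3-(4-methoxybenzyloxy)-2,3-dihydro-4H-chromen-4-one | CC(C)=CCC/C(C)=C/COc1ccc2c(c1)O[C@H](c1ccc(O[Si](C(C)C)(C(C)C)C(C)C)c(O[Si](C(C)C)(C(C)C)C(C)C)c1)[C@@H](OCc1ccc(OC)cc1)C2=O | intermediate
12 | (2R,3R)-2-[3,4-bis(triisopropylsilyloxy)phenyl]-7-(geranyloxy)-3-hydroxy-2,3-dihydro-4H-chromen-4-one | CC(C)=CCC/C(C)=C/COc1ccc2c(c1)O[C@H](c1ccc(O[Si](C(C)C)(C(C)C)C(C)C)c(O[Si](C(C)C)(C(C)C)C(C)C)c1)[C@@H](O)C2=O | intermediate
13 | (2R,3R)-2-(3,4-dihydroxyphenyl)-7-(geranyloxy)-3-hydroxy-2,3-dihydro-4H-chromen-4-one | CC(C)=CCC/C(C)=C/COc1ccc2c(c1)O[C@H](c1ccc(O)c(O)c1)[C@@H](O)C2=O | target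

Total step count: 7. Longest linear sequence: 6 steps (steps 1, 2, 4, 5, 6, 7 from compound 1).

Steps most likely to fail

1. Step 4. The 1,2-proton shift of the ylide (plain O–H insertion) may outrun addition to the electron-rich aldehyde, and the anti and facial control may be incomplete. Fallback, setting out from 5 and returning at 10: the two bond formations are separated. Rh2(OAc)4-catalysed O–H insertion of 8 into 5, without acid or aldehyde, gives 1-[2-fluoro-4-(geranyloxy)phenyl]-2-(4-methoxybenzyloxy)ethanone F1. Soft enolisation of F1 with dicyclohexylboron chloride (Cy2BCl)/Et3N and addition of 7 through a closed transition state (E enolate expected, hence anti) gives the racemic anti aldol, that is 10 together with its (2S,3S)-enantiomer F2; any syn isomer is removed on silica. Preparative chromatography on a chiral stationary phase then delivers 10.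

2. Step 5. Retro-aldol cleavage, enolisation at C3 with dehydration, or silyl transfer to the alkoxide may compete with fluoride displacement and erode both stereocentres. Fallback, setting out from 2 and returning at 12: ring C is brought in preformed, so no aldolate is ever generated. Commercial 7-hydroxy-4H-chromen-4-one is O-alkylated with 2 (K2CO3, acetone) to 7-(geranyloxy)-4H-chromen-4-one F3. 4-Bromobenzene-1,2-diol is silylated (TIPSCl, imidazole) to 4-bromo-1,2-bis(triisopropylsilyloxy)benzene F4, and n-BuLi then B(OMe)3 and aqueous work-up convert it into [3,4-bis(triisopropylsilyloxy)phenyl]boronic acid F5. Enantioselective conjugate addition of F5 to F3 with Pd(OCOCF3)2 (divalent palladium), a chiral 4-tert-butyl-2-(pyridin-2-yl)oxazoline ligand of the appropriate hand, NH4PF6 and water in ClCH2CH2Cl at 60 °C should give (2S)-2-[3,4-bis(triisopropylsilyloxy)phenyl]-7-(geranyloxy)-2,3-dihydro-4H-chromen-4-one F6. Its sodium enolate (NaN(SiMe3)2, THF, −78 °C) is hydroxylated with 2-(phenylsulfonyl)-3-phenyloxaziridine on the face anti to the C2 aryl group, which should give the 2,3-trans alcohol 12.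

3. Step 6. Hydride abstraction at the allylic OCH2 of the geranyl ether may compete with the slow oxidation of the ketone-deactivated PMB ether, costing the side chain. Fallback, setting out from 5 and 7 and returning at 12: the oxidative unmasking is replaced by an isomerisation–hydrolysis. Prop-2-en-1-ol takes the place of 8 in the three-component coupling of step 4 and should give (2R,3R)-2-(allyloxy)-3-[3,4-bis(triisopropylsilyloxy)phenyl]-1-[2-fluoro-4-(geranyloxy)phenyl]-3-hydroxypropan-1-one F7. The ring closure of step 5 then gives (2R,3R)-3-(allyloxy)-2-[3,4-bis(triisopropylsilyloxy)phenyl]-7-(geranyloxy)-2,3-dihydro-4H-chromen-4-one F8. Hydrogen-activated [Ir(cod)(PMePh2)2]PF6 in THF isomerises only the monosubstituted allyl group, giving (2R,3R)-2-[3,4-bis(triisopropylsilyloxy)phenyl]-7-(geranyloxy)-3-(prop-1-en-1-yloxy)-2,3-dihydro-4H-chromen-4-one F9 (E/Z mixture) and leaving the trisubstituted geranyl alkenes alone. Brief dilute aqueous HCl in THF hydrolyses the enol ether to 12.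

Further compounds
F1 | step 4 | 1-[2-fluoro-4-(geranyloxy)phenyl]-2-(4-methoxybenzyloxy)ethanone | CC(C)=CCC/C(C)=C/COc1ccc(C(=O)COCc2ccc(OC)cc2)c(F)c1
F2 | step 4 | (2S,3S)-3-[3,4-bis(triisopropylsilyloxy)phenyl]-1-[2-fluoro-4-(geranyloxy)phenyl]-3-hydroxy-2-(4-methoxybenzyloxy)propan-1-one | CC(C)=CCC/C(C)=C/COc1ccc(c(F)c1)C(=O)[C@@H](OCc1ccc(OC)cc1)[C@@H](O)c1ccc(O[Si](C(C)C)(C(C)C)C(C)C)c(O[Si](C(C)C)(C(C)C)C(C)C)c1
F3 | step 5 | 7-(geranyloxy)-4H-chromen-4-one | CC(C)=CCC/C(C)=C/COc1ccc2c(c1)OC=CC2=O
F4 | step 5 | 4-bromo-1,2-bis(triisopropylsilyloxy)benzene | Brc1ccc(O[Si](C(C)C)(C(C)C)C(C)C)c(O[Si](C(C)C)(C(C)C)C(C)C)c1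
F5 | step 5 | [3,4-bis(triisopropylsilyloxy)phenyl]boronic acid | OB(O)c1ccc(O[Si](C(C)C)(C(C)C)C(C)C)c(O[Si](C(C)C)(C(C)C)C(C)C)c1
F6 | step 5 | (2S)-2-[3,4-bis(triisopropylsilyloxy)phenyl]-7-(geranyloxy)-2,3-dihydro-4H-chromen-4-one | CC(C)=CCC/C(C)=C/COc1ccc2c(c1)O[C@H](c1ccc(O[Si](C(C)C)(C(C)C)C(C)C)c(O[Si](C(C)C)(C(C)C)C(C)C)c1)CC2=O
F7 | step 6 | (2R,3R)-2-(allyloxy)-3-[3,4-bis(triisopropylsilyloxy)phenyl]-1-[2-fluoro-4-(geranyloxy)phenyl]-3-hydroxypropan-1-one | CC(C)=CCC/C(C)=C/COc1ccc(c(F)c1)C(=O)[C@H](OCC=C)[C@H](O)c1ccc(O[Si](C(C)C)(C(C)C)C(C)C)c(O[Si](C(C)C)(C(C)C)C(C)C)c1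
F8 | step 6 | (2R,3R)-3-(allyloxy)-2-[3,4-bis(triisopropylsilyloxy)phenyl]-7-(geranyloxy)-2,3-dihydro-4H-chromen-4-one | CC(C)=CCC/C(C)=C/COc1ccc2c(c1)O[C@H](c1ccc(O[Si](C(C)C)(C(C)C)C(C)C)c(O[Si](C(C)C)(C(C)C)C(C)C)c1)[C@@H](OCC=C)C2=O
F9 | step 6 | (2R,3R)-2-[3,4-bis(triisopropylsilyloxy)phenyl]-7-(geranyloxy)-3-(prop-1-en-1-yloxy)-2,3-dihydro-4H-chromen-4-one (E/Z mixture) | CC(C)=CCC/C(C)=C/COc1ccc2c(c1)O[C@H](c1ccc(O[Si](C(C)C)(C(C)C)C(C)C)c(O[Si](C(C)C)(C(C)C)C(C)C)c1)[C@@H](OC=CC)C2=O
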